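**Plan**

- Retrosynthesis: the 5-hydroxyl is traced back to a methyl ether, and the target is then cut at the C2–C1' bond that joins ring C to ring B.
- Enabling feature: this bond lies between C3 of ring C and the 2'-oxygen of ring B. A carboxyl carbon on C3, esterified to the 2'-oxygen, holds the chromone C2–H next to a C1'–Br bond, so the bond can form inside a six-membered lactone.
- Further cuts: the ester C–O bond, the O1–C2 and C2–C3 bonds of ring C (C2 and the carboxyl carbon both come from a formamide), and the C4–C4a and C8a–O1 bonds at ring A.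
- Forward: a tetramethoxybenzene is formylated, turned into the phenol and C-acetylated (ring A). Ring C is closed as a 3-formylchromone and oxidised to the acid, ring B is attached as its ester, and the lactone ring closes in the key step. The bridge carbon then leaves as CO2 and the 5-methyl ether is cleaved last.
- Stereochemistry: the target has no stereocentre, so nothing has to be set or protected.

Key step: step 8

Remark on the chemistry: a free 2'-hydroxy 3-carboxylic acid would close back to the lactone on acidification, so the bridge carbon is removed by full alkaline opening to a diaroylacetic acid, which loses CO2, and ring C is then closed again with acid.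

**Route**

Step 1
Reactants: 1 1,2,3,4-tetramethoxybenzene
Product: 3 2,3,4,5-tetramethoxybenzaldehyde, via iminium chloride 2 (not isolated)
Conditions: POCl3, DMF, 0 to 90 °C; then H2O, 60 °C
Reagents that add atoms: N,N-dimethylformamide, CN(C)C=O; water, O
Why: Vilsmeier–Haack formylation should attack one of the two equivalent free positions of the electron-rich ring, each para to one methoxy group and ortho to another, and hydrolysis of the iminium salt releases the aldehyde.

Step 2
Reactants: 3 2,3,4,5-tetramethoxybenzaldehyde
Product: 5 2,3,4,5-tetramethoxyphenol, via aryl formate 4 (not isolated)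
Conditions: mCPBA, CH2Cl2, 0 °C to rt; then K2CO3 (cat.), MeOH, rt
Reagents that add atoms: mCPBA, O=C(OO)c1cccc(Cl)c1
Why: Baeyer–Villiger oxidation of an electron-rich benzaldehyde proceeds with aryl migration to the aryl formate, which catalytic carbonate in methanol should cleave by transesterification to the phenol.

Step 3
Reactants: 5 2,3,4,5-tetramethoxyphenol
Product: 6 1-(2-hydroxy-3,4,5,6-tetramethoxyphenyl)ethan-1-one
Conditions: AcOH, BF3·OEt2 (3 equiv), 90 °C; then H2O
Reagents that add atoms: acetic acid, CC(=O)O
Why: Friedel–Crafts acylation of the phenol (equivalent to O-acetylation and Fries rearrangement) can only occupy the single free ring position, which is ortho to the hydroxyl, and the chelated ortho-hydroxy ketone should resist further reaction.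

Step 4
Reactants: 6 1-(2-hydroxy-3,4,5,6-tetramethoxyphenyl)ethan-1-one
Product: 8 5,6,7,8-tetramethoxy-4-oxo-4H-chromene-3-carbaldehyde, via chromone iminium chloride 7 (not isolated)
Conditions: POCl3, DMF, 0 to 50 °C; then ice-water
Reagents that add atoms: N,N-dimethylformamide, CN(C)C=O; water, O
Why: The Vilsmeier–Haack reaction of an ortho-hydroxyacetophenone formylates the methyl group twice and the phenol closes onto the first aminomethylene carbon, the standard route to 3-formylchromones, while the fully substituted benzene ring offers no competing site.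

Step 5
Reactants: 8 5,6,7,8-tetramethoxy-4-oxo-4H-chromene-3-carbaldehyde
Product: 9 5,6,7,8-tetramethoxy-4-oxo-4H-chromene-3-carboxylic acid
Conditions: NaClO2, NaH2PO4, 2-methyl-2-butene, t-BuOH/H2O, rt
Reagents that add atoms: sodium chlorite NaClO2, [Na+].[O-]Cl=O
Why: Pinnick oxidation should convert the aldehyde to the acid under buffered, weakly acidic conditions that leave the base-sensitive pyranone closed, with the alkene scavenging hypochlorite.

Step 6
Reactants: 10 3,4-dimethoxyphenol
Product: 11 2-bromo-4,5-dimethoxyphenol
Conditions: NBS, MeCN, 0 °C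
Reagents that add atoms: N-bromosuccinimide, O=C1CCC(=O)N1Br
Why: Electrophilic aromatic bromination should occur at C6 of the phenol, ortho to the hydroxyl, para to the 3-methoxy group and less hindered than C2, which places bromine on the carbon that later becomes C1' of ring B.

Step 7
Reactants: 9 5,6,7,8-tetramethoxy-4-oxo-4H-chromene-3-carboxylic acid; 11 2-bromo-4,5-dimethoxyphenol
Product: 13 2-bromo-4,5-dimethoxyphenyl 5,6,7,8-tetramethoxy-4-oxo-4H-chromene-3-carboxylate, via acid chloride 12 (not isolated)
Conditions: (COCl)2, DMF (cat.), CH2Cl2, 0 °C to rt; then 11, pyridine, CH2Cl2, 0 °C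
Reagents that add atoms: none
Why: Acyl chloride formation followed by O-acylation of the phenol is a standard aryl ester synthesis, and the low temperature and the weakly nucleophilic base should limit conjugate attack at C2 of the pyranone.

Step 8
Reactants: 13 2-bromo-4,5-dimethoxyphenyl 5,6,7,8-tetramethoxy-4-oxo-4H-chromene-3-carboxylate
Product: 14 2,3,8,9,10,11-hexamethoxy-6H,7H-chromeno[4,3-b]chromene-6,7-dione (lactone-bridged flavone)
Conditions: Pd(OAc)2 (10 mol %), PCy3·HBF4 (20 mol %), PivOH (30 mol %), K2CO3 (2 equiv), anhydrous degassed DMA, 110 °C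
Reagents that add atoms: none
Why: Zerovalent palladium, formed from Pd(OAc)2 and PCy3, inserts into the C–Br bond of ring B; the arylpalladium bromide (divalent palladium) exchanges bromide for pivalate and cleaves the C2–H bond of ring C by concerted metalation–deprotonation, and reductive elimination from the seven-membered palladacycle forms the C2–C1' bond. The closest known reaction type is the palladium-catalysed intramolecular direct arylation of 2-haloaryl esters and aryl 2-halobenzoates to benzo[c]chromen-6-ones. The one ring that closes is the six-membered lactone (C2, C3, the carboxyl carbon, the ester oxygen, C2', C1'), closed by C–C bond formation in a 6-endo sense with respect to the C2=C3 bond. No stereocentre is created, so no element of stereocontrol is needed. The step needs site selectivity: ring C has only one C–H bond, acidified by the ring oxygen and two carbonyl groups, and the tether can reach no other carbon, while on ring B the halogen next to the ester oxygen decides which carbon is joined. It also needs the aryl ester to survive, which the anhydrous, poorly nucleophilic carbonate–pivalate base is chosen to allow.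

Step 9
Reactants: 14 2,3,8,9,10,11-hexamethoxy-6H,7H-chromeno[4,3-b]chromene-6,7-dione
Product: 17 2-(2-hydroxy-4,5-dimethoxyphenyl)-5,6,7,8-tetramethoxy-4H-chromen-4-one, via diaroylacetic acid 15 (not isolated), via 1,3-diketone 16 (not isolated)
Conditions: 2 M KOH, EtOH/H2O, 80 °C, N2; then conc. HCl, AcOH, 100 °C
Reagents that add atoms: none
Why: Hot alkali should hydrolyse the lactone and open the doubly activated pyranone at C2 (saponification with ring fission, as known for 3-acylchromones and 3-acyl-4-hydroxycoumarins), the diaroylacetic acid loses CO2 on acidification as a doubly activated β-keto acid, and acid-catalysed cyclodehydration of the 1,3-diketone, the closing stage of a Baker–Venkataraman flavone synthesis, should restore ring C through the ring A phenol because the ring B carbonyl is unhindered and its cation is stabilised by the para 4'-methoxy group, whereas the ring A carbonyl is shielded by two ortho substituents.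

Step 10
Reactants: 17 2-(2-hydroxy-4,5-dimethoxyphenyl)-5,6,7,8-tetramethoxy-4H-chromen-4-one
Product: 18 agehoustin F
Conditions: BCl3 (2.5 equiv), CH2Cl2, −78 to 0 °C; then H2O
Reagents that add atoms: none
Why: BCl3 binds the C4 carbonyl and should cleave only the peri 5-methyl ether through a six-membered chelate (Lewis-acid-mediated selective demethylation), while the other five methoxy groups lack this assistance and the 2'-borate is hydrolysed on work-up.

**Compound list**

1 | 1,2,3,4-tetramethoxybenzene | COc1ccc(OC)c(OC)c1OC | starting material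
2 | dimethyl[(2,3,4,5-tetramethoxyphenyl)methylidene]ammonium chloride | C[N+](C)=Cc1cc(OC)c(OC)c(OC)c1OC.[Cl-] | intermediate
3 | 2,3,4,5-tetramethoxybenzaldehyde | O=Cc1cc(OC)c(OC)c(OC)c1OC | intermediate
4 | 2,3,4,5-tetramethoxyphenyl formate | O=COc1cc(OC)c(OC)c(OC)c1OC | intermediate
5 | 2,3,4,5-tetramethoxyphenol | Oc1cc(OC)c(OC)c(OC)c1OC | intermediate
6 | 1-(2-hydroxy-3,4,5,6-tetramethoxyphenyl)ethan-1-one | CC(=O)c1c(O)c(OC)c(OC)c(OC)c1OC | intermediate
7 | dimethyl[(5,6,7,8-tetramethoxy-4-oxo-4H-chromen-3-yl)methylidene]ammonium chloride | C[N+](C)=Cc1coc2c(OC)c(OC)c(OC)c(OC)c2c1=O.[Cl-] | intermediate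
8 | 5,6,7,8-tetramethoxy-4-oxo-4H-chromene-3-carbaldehyde | O=Cc1coc2c(OC)c(OC)c(OC)c(OC)c2c1=O | intermediate
9 | 5,6,7,8-tetramethoxy-4-oxo-4H-chromene-3-carboxylic acid | O=C(O)c1coc2c(OC)c(OC)c(OC)c(OC)c2c1=O | intermediate
10 | 3,4-dimethoxyphenol | COc1ccc(O)cc1OC | starting material
11 | 2-bromo-4,5-dimethoxyphenol | COc1cc(O)c(Br)cc1OC | intermediate
12 | 5,6,7,8-tetramethoxy-4-oxo-4H-chromene-3-carbonyl chloride | O=C(Cl)c1coc2c(OC)c(OC)c(OC)c(OC)c2c1=O | intermediate
13 | 2-bromo-4,5-dimethoxyphenyl 5,6,7,8-tetramethoxy-4-oxo-4H-chromene-3-carboxylate | COc1cc(Br)c(OC(=O)c2coc3c(OC)c(OC)c(OC)c(OC)c3c2=O)cc1OC | intermediate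
14 | 2,3,8,9,10,11-hexamethoxy-6H,7H-chromeno[4,3-b]chromene-6,7-dione | COc1cc2c(cc1OC)oc(=O)c1c2oc2c(OC)c(OC)c(OC)c(OC)c2c1=O | intermediate
15 | 2-(2-hydroxy-4,5-dimethoxybenzoyl)-3-(2-hydroxy-3,4,5,6-tetramethoxyphenyl)-3-oxopropanoic acid | COc1cc(O)c(C(=O)C(C(=O)O)C(=O)c2c(O)c(OC)c(OC)c(OC)c2OC)cc1OC | intermediate
16 | 1-(2-hydroxy-4,5-dimethoxyphenyl)-3-(2-hydroxy-3,4,5,6-tetramethoxyphenyl)propane-1,3-dione | COc1cc(O)c(C(=O)CC(=O)c2c(O)c(OC)c(OC)c(OC)c2OC)cc1OC | intermediate
17 | 2-(2-hydroxy-4,5-dimethoxyphenyl)-5,6,7,8-tetramethoxy-4H-chromen-4-one | COc1cc(O)c(-c2cc(=O)c3c(OC)c(OC)c(OC)c(OC)c3o2)cc1OC | intermediate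
18 | agehoustin F, 5-hydroxy-2-(2-hydroxy-4,5-dimethoxyphenyl)-6,7,8-trimethoxy-4H-chromen-4-one | COc1cc(O)c(-c2cc(=O)c3c(O)c(OC)c(OC)c(OC)c3o2)cc1OC | target

**Step count and risks**

Total step count: 10. Longest linear sequence: 9 steps (steps 1 to 5 and 7 to 10, from compound 1); step 6 is the one-step ring B branch.

Steps most likely to fail:

Step 8 (key step). The aryl ester may be cleaved by carbonate or adventitious hydroxide, the freed phenoxide may add to C2 and open the pyranone, or bromine may be lost reductively before C–H metalation. Fallback: acid 9, through chloride 12, would be esterified with the bromine-free phenol 10 as in step 7 to give 3,4-dimethoxyphenyl 5,6,7,8-tetramethoxy-4-oxo-4H-chromene-3-carboxylate F1. This ester would be cyclised by twofold C–H activation under divalent palladium catalysis (Pd(OAc)2, AgOAc, PivOH, 110 °C), a dehydrogenative coupling in an acidic medium without carbonate. Palladation of ring B should prefer the less hindered ortho position para to the 3-methoxy group, which gives the same substitution pattern. The fallback sets out from 9 and 10 and returns to the route at lactone 14.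

Step 9. Hot alkali may fragment the tricarbonyl and dicarbonyl anions by retro-Claisen cleavage, the opening may stall at a singly opened dianion that reverts to 14 on acidification, or ring closure may run through the ring B phenol onto the ring A carbonyl. Fallback: lactone 14 would be opened with KOH in aqueous DMSO at room temperature and the phenoxide benzylated in the same flask with benzyl bromide. Acidification would give 2-[2-(benzyloxy)-4,5-dimethoxyphenyl]-5,6,7,8-tetramethoxy-4-oxo-4H-chromene-3-carboxylic acid F2, which cannot relactonise. Protodecarboxylation with ring C intact (Cu2O, 1,10-phenanthroline, NMP/quinoline, 170 °C) would give 2-[2-(benzyloxy)-4,5-dimethoxyphenyl]-5,6,7,8-tetramethoxy-4H-chromen-4-one F3. Hydrogenolysis (H2, palladium on carbon (Pd/C), EtOAc) then returns to the route at 17.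

Step 7. The phenol or pyridine may add to C2 of the acyl chloride and open the pyranone instead of acylating oxygen. Fallback: acetophenone 6 would be condensed with N,N-dimethylformamide dimethyl acetal (toluene, 100 °C) to (E)-3-(dimethylamino)-1-(2-hydroxy-3,4,5,6-tetramethoxyphenyl)prop-2-en-1-one F4. Iodine in CHCl3 at rt would close ring C to 3-iodo-5,6,7,8-tetramethoxy-4H-chromen-4-one F5. Palladium-catalysed aryloxycarbonylation (Pd(OAc)2, Xantphos, CO at 1 atm, Et3N, toluene, 80 °C) with phenol 11 would then give ester 13, where the route resumes. The iodide on the electron-poor chromone should undergo oxidative addition well before the bromide on the electron-rich phenol. This path bypasses steps 4, 5 and 7.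

**Further compounds**

F1 | step 8 | 3,4-dimethoxyphenyl 5,6,7,8-tetramethoxy-4-oxo-4H-chromene-3-carboxylate | COc1ccc(OC(=O)c2coc3c(OC)c(OC)c(OC)c(OC)c3c2=O)cc1OC
F2 | step 9 | 2-[2-(benzyloxy)-4,5-dimethoxyphenyl]-5,6,7,8-tetramethoxy-4-oxo-4H-chromene-3-carboxylic acid | COc1cc(OCc2ccccc2)c(-c2oc3c(OC)c(OC)c(OC)c(OC)c3c(=O)c2C(=O)O)cc1OC
F3 | step 9 | 2-[2-(benzyloxy)-4,5-dimethoxyphenyl]-5,6,7,8-tetramethoxy-4H-chromen-4-one | COc1cc(OCc2ccccc2)c(-c2cc(=O)c3c(OC)c(OC)c(OC)c(OC)c3o2)cc1OC
F4 | step 7 | (E)-3-(dimethylamino)-1-(2-hydroxy-3,4,5,6-tetramethoxyphenyl)prop-2-en-1-one | CN(C)/C=C/C(=O)c1c(O)c(OC)c(OC)c(OC)c1OC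
F5 | step 7 | 3-iodo-5,6,7,8-tetramethoxy-4H-chromen-4-one | COc1c(OC)c(OC)c2occ(I)c(=O)c2c1OC
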